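**Plan**

- Labels (target 42): C1 = quaternary C next to the lactam C=O (C13); C2 = quaternary C carrying CH2OAc (C21) and the chain C15–C19 (C17 OH, C18 Me, C19 on N); C3 = CH carrying NCH2 (C14); C4–C5 = CH2CH2; C6=C7 = ring alkene (C7 on C1); C8 = ring-fusion CH; C9 = CHCO2Me; C10 = CH2 between C9 and C1; C11–C12 = CH2CH2 from C8 to C6. Ring A = cyclopentane C1/C7–C10, ring B = cyclopentene C6–C8/C11/C12, ring C = cycloheptene C1–C7, ring D = six-membered N-ring, ring E = nine-membered N-ring.
- Cuts, late to early: C14=O of a six-membered imide and its N–C19 bond (Mitsunobu), then C17–C18 (aldol) and C16–C17 (hydroformylation), which leaves a vinyl group on C2.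
- Enabling feature: C1 and C2, both quaternary, are adjacent atoms of ring C, and C13 on C1 is cis to the two-carbon arm on C2. With that arm as a vinyl group, ring C is the product of an ester-enolate Claisen shift; cutting C1–C2 opens it to an eleven-membered allylic lactone.
- The lactone is cut at C5–C6 (B-alkyl Suzuki) and at its ester C–O bond into a diquinane keto acid (rings A and B) and a skipped-diene allylic alcohol.
- Forward: Diels–Alder adduct and oxidative cleavage give rings A/B; esterification and Suzuki coupling give the eleven-membered ring; ring contraction gives ring C; anhydride then imide closes ring D; Mitsunobu closes ring E; the imide C14=O is removed last.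
- Stereochemistry: C8 and C9 from a catalytic enantioselective endo Diels–Alder reaction; C3 from Cu-catalysed allylic substitution, secured cis to C13 by anhydride closure; C1 and C2 from the Claisen shift; C17 and C18 from an auxiliary-controlled syn aldol.

Key step: step 17

Remark: the antipodes of the two chiral catalysts (steps 1 and 12) are taken to be those that deliver 3 and 19 as drawn; both catalysts are available in either enantiomeric form.

**Route**

Step 1
Reactants: 1 cyclopenta-1,3-diene (freshly cracked); 2 cyclopent-2-en-1-one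
Product: 3 endo-tricyclo[5.2.1.0^2,6]dec-8-en-3-one
Conditions: (S)-B-(o-tolyl)oxazaborolidine from (S)-diphenylprolinol, protonated with Tf2NH (20 mol%), CH2Cl2, −40 to −20 °C
Reagents that add atoms: none
Why: An oxazaborolidinium-catalysed enantioselective Diels–Alder reaction should give the endo adduct, in which the future C1 and C9 carboxyl carbons (the C8=C9 bridge of 3) are cis to ring B, with the catalyst fixing the absolute configuration of the future C8 and C9.

Step 2
Reactants: 3 endo-tricyclo[5.2.1.0^2,6]dec-8-en-3-one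
Product: 4 endo alcohol (OH on the concave face, pointing to the alkene bridge)
Conditions: NaBH4, MeOH, 0 °C
Reagents that add atoms: none
Why: Hydride should add from the open convex face of the ketone, so the hydroxyl ends up next to the alkene carbon that becomes C13 and can later tell the two carboxyl groups apart.

Step 3
Reactants: 4 endo alcohol
Product: 6 lactone acid, via hydroxy diacid 5 (not isolated)
Conditions: O3, CH2Cl2/MeOH, −78 °C; then HCO2H, 30% H2O2, 60 °C
Reagents that add atoms: ozone [O-][O+]=O; hydrogen peroxide OO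
Why: Ozonolysis with performic acid work-up should give the all-cis hydroxy diacid, and only the carboxyl on C1 can close a cis-fused five-membered lactone onto the C6 hydroxyl, which leaves the C9 carboxyl free.

Step 4
Reactants: 6 lactone acid
Product: 7 lactone methyl ester
Conditions: Me3SiCHN2, toluene/MeOH, 0 °C
Reagents that add atoms: (trimethylsilyl)diazomethane C[Si](C)(C)C=[N+]=[N-]
Why: O-Methylation of the free acid with a diazomethane equivalent is neutral and should leave the epimerisable C9 centre untouched.

Step 5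
Reactants: 7 lactone methyl ester
Product: 9 keto acid, via lithium hydroxy carboxylate 8 (not isolated)
Conditions: LiOH·H2O (1.05 equiv), THF/H2O, 0 °C; then RuCl3·xH2O (cat.), NaIO4, MeCN/H2O, 0 °C; then 1 M HCl
Reagents that add atoms: lithium hydroxide [Li+].[OH-]
Why: The strained γ-lactone should saponify much faster than the hindered secondary methyl ester, and the hydroxy carboxylate, which cannot relactonise in base, is oxidised in the same flask to the C6 ketone (catalytic RuO4 oxidation).

Step 6
Reactants: 10 but-2-yne-1,4-diol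
Product: 11 4-[(tert-butyldimethylsilyl)oxy]but-2-yn-1-ol
Conditions: NaH (1.0 equiv), THF, 0 °C; t-BuMe2SiCl (1.0 equiv)
Reagents that add atoms: tert-butyldimethylsilyl chloride CC(C)(C)[Si](C)(C)Cl
Why: Silylation of the sparingly soluble monosodium alkoxide is a standard way to monoprotect a symmetrical diol.

Step 7
Reactants: 11 4-[(tert-butyldimethylsilyl)oxy]but-2-yn-1-ol
Product: 13 (Z)-4-[(tert-butyldimethylsilyl)oxy]-3-iodobut-2-en-1-ol, via sodium alkenylalanate 12 (not isolated)
Conditions: NaAlH2(OCH2CH2OMe)2, THF, 0 °C to rt; then I2, THF, −78 °C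
Reagents that add atoms: iodine II
Why: Hydroxyl-directed trans-hydroalumination places aluminium on the distal alkyne carbon in a five-membered alanate, and iodinolysis with retention should give the iodide cis to CH2OH, which fixes the geometry of the later trisubstituted alkene.

Step 8
Reactants: 13 (Z)-4-[(tert-butyldimethylsilyl)oxy]-3-iodobut-2-en-1-ol
Product: 14 triethylsilyl ether of 13
Conditions: Et3SiCl, imidazole, CH2Cl2, 0 °C
Reagents that add atoms: chlorotriethylsilane CC[Si](Cl)(CC)CC
Why: The free hydroxyl would otherwise tie up the cis boron atom of the next intermediate as a cyclic borate; a triethylsilyl ether can later be removed in the presence of the tert-butyldimethylsilyl ether.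

Step 9
Reactants: 14 triethylsilyl ether of 13
Product: 15 alkenyl pinacol boronate (boron cis to CH2OSiEt3)
Conditions: B2pin2, PdCl2(PPh3)2 (3 mol%), PPh3, KOPh, toluene, 50 °C
Reagents that add atoms: bis(pinacolato)diboron CC1(C)OB(OC1(C)C)B1OC(C)(C)C(C)(C)O1
Why: Miyaura borylation of an alkenyl iodide proceeds with retention of alkene geometry, and the phenoxide conditions suppress homocoupling.

Step 10
Reactants: 16 (E)-but-2-ene-1,4-diol (3 equiv)
Product: 17 (E)-4-[(4-methoxybenzyl)oxy]but-2-en-1-ol
Conditions: NaH (1.0 equiv), 4-MeOC6H4CH2Cl (1.0 equiv), Bu4NI (cat.), THF/DMF, 0 °C to rt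
Reagents that add atoms: 4-methoxybenzyl chloride COc1ccc(CCl)cc1
Why: Williamson monoalkylation of the diol used in excess should give the mono ether.

Step 11
Reactants: 17 (E)-4-[(4-methoxybenzyl)oxy]but-2-en-1-ol
Product: 18 diethyl (E)-4-[(4-methoxybenzyl)oxy]but-2-enyl phosphate
Conditions: ClP(O)(OEt)2, pyridine, DMAP (cat.), CH2Cl2, 0 °C
Reagents that add atoms: diethyl chlorophosphate CCOP(=O)(Cl)OCC
Why: O-Phosphorylation turns the primary allylic alcohol into the leaving group used in copper-catalysed allylic substitution.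

Step 12
Reactants: 15 alkenyl pinacol boronate; 18 allylic phosphate
Product: 19 (2E,4S)-skipped diene, triethylsilyl ether
Conditions: CuCl (10 mol%), enantiopure sulfonate-substituted imidazolinium salt (N-heterocyclic carbene precursor, 11 mol%), NaOMe (1.5 equiv), THF, 22 °C
Reagents that add atoms: none
Why: In this enantioselective copper-catalysed allylic substitution the alkenyl group passes from the methoxyborate to copper and adds SN2′ to the E-allylic phosphate, so the chiral carbene–copper complex sets C3 between the two alkenes and the alkenyl geometry is retained.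

Step 13
Reactants: 19 skipped diene, triethylsilyl ether
Product: 20 (2E,4S)-3-{[(tert-butyldimethylsilyl)oxy]methyl}-4-{[(4-methoxybenzyl)oxy]methyl}hexa-2,5-dien-1-ol
Conditions: PPTS (0.2 equiv), MeOH/CH2Cl2, 0 °C
Reagents that add atoms: none
Why: Mild acidic methanolysis should cleave the primary triethylsilyl ether well before the tert-butyldimethylsilyl ether, and the 4-methoxybenzyl ether is inert.

Step 14
Reactants: 9 keto acid; 20 allylic alcohol
Product: 21 keto ester
Conditions: EDC·HCl, DMAP (0.2 equiv), CH2Cl2, 0 °C to rt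
Reagents that add atoms: none
Why: Steglich esterification of a primary allylic alcohol is reliable, and epimerisation at C1 does not matter because that centre is enolised in step 17.

Step 15
Reactants: 21 keto ester
Product: 22 enol triflate (C6=C7)
Conditions: Tf2O (1.3 equiv), 2,6-di-tert-butyl-4-methylpyridine (1.5 equiv), CH2Cl2, 0 °C to rt
Reagents that add atoms: triflic anhydride O=S(=O)(OS(=O)(=O)C(F)(F)F)C(F)(F)F
Why: O-Triflation followed by proton loss under non-basic conditions should favour the more substituted enol triflate at the ring fusion, without a strong base that could epimerise C9.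

Step 16
Reactants: 22 enol triflate
Product: 24 eleven-membered allylic lactone, via B-alkyl-9-BBN adduct 23 (not isolated)
Conditions: 9-BBN (1.5 equiv), THF, 0 °C to rt; then syringe-pump addition to Pd(dppf)Cl2 (15 mol%), AsPh3, Cs2CO3, DMF/THF/H2O, 50 °C (final 2 mM)
Reagents that add atoms: none
Why: 9-BBN should hydroborate only the monosubstituted vinyl group, and an intramolecular B-alkyl Suzuki–Miyaura coupling then joins C5 to C6; two ring-cis alkenes and an s-trans ester keep transannular strain low.

Step 17
Reactants: 24 eleven-membered allylic lactone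
Product: 27 tricyclic cycloheptene acid, via silyl ketene acetal 25 (not isolated), via trimethylsilyl ester 26 (not isolated)
Conditions: KN(SiMe3)2 (1.3 equiv), Me3SiCl/Et3N, THF/toluene, −78 °C, then 60 °C; 1 M citric acid work-up
Reagents that add atoms: none
Why: Proposed new method: KN(SiMe3)2 removes the C1–H of the lactone (α to the carbonyl and allylic to C6=C7) and Me3SiCl traps the enolate as cyclic silyl ketene acetal 25, whose O–C(=C)···C=C–C array undergoes a concerted suprafacial [3,3] shift on warming; this makes the C1–C2 bond, breaks the O–CH2 bond and gives silyl ester 26, which is hydrolysed on work-up. The closest known reaction type is the ring-contracting Ireland–Claisen rearrangement of macrocyclic allylic lactones to cis-2-vinylcycloalkanecarboxylic acids, which has not been shown for two fully substituted termini. Ring C is closed transannularly, by C–C bond formation across the eleven-membered ring through a boat-like six-membered array, so the ring contracts by four atoms. C1 and C2 are fixed relative to each other by the ring: because C3 is cis to the OCH2 group on the alkene and is tied back to C6, C13 and the new vinyl group can only end up cis on the cycloheptene; their sense relative to C8/C9 is directed by the C3 stereocentre, which should keep its CH2O(4-methoxybenzyl) group pointing outward in the reacting array. The step needs site-selective enolisation (C1–H over the C9 ester α-H, secured by the double activation of C1–H, a small excess of base and internal silyl quench) and π-facial selectivity (secured by C3). Because C3 is later secured cis by anhydride closure in step 20, the antipode of fragment 20 can serve as the director if the facial sense proves opposite.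

Step 18
Reactants: 27 tricyclic cycloheptene acid
Product: 28 hydroxy acid
Conditions: DDQ (1.3 equiv), CH2Cl2/aq. NaHCO3 buffer, 0 °C; kept as the sodium salt and used at once
Reagents that add atoms: none
Why: Oxidative cleavage of the 4-methoxybenzyl ether leaves the silyl ether and the alkenes alone, and handling the product as its carboxylate prevents lactonisation onto C14–OH.

Step 19
Reactants: 28 hydroxy acid
Product: 29 C13,C14-diacid
Conditions: TEMPO (0.2 equiv), PhI(OAc)2 (2.5 equiv), MeCN/aq. NaHCO3, rt; then acidify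
Reagents that add atoms: water O
Why: Oxoammonium oxidation takes the unhindered primary alcohol through the aldehyde hydrate to the acid; raising C14 to the carboxyl level makes C3 enolisable and sets up the bridging anhydride.

Step 20
Reactants: 29 C13,C14-diacid
Product: 30 bridged cyclic anhydride
Conditions: Ac2O, NaOAc (0.5 equiv), 100 °C
Reagents that add atoms: none
Why: The six-membered anhydride can close only when C13 and C14 are cis (1,3-diaxial on ring C), and any C3 epimer would equilibrate through the enol of its mixed anhydride and drain into the same anhydride, so C3 is secured here.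

Step 21
Reactants: 30 bridged cyclic anhydride
Product: 32 bridged N–H imide (ring D), via amic acid 31 (not isolated)
Conditions: NH3 (0.5 M in dioxane, 3 equiv), THF, 0 °C to rt; concentrate; then Ac2O, NaOAc, 80 °C
Reagents that add atoms: ammonia N
Why: Ammonia should open the anhydride at the less hindered carbonyl C14 (C13 lies between two quaternary carbons), and dehydration of the amic acid recloses the ring as the imide, which installs the nitrogen with an acidic N–H.

Step 22
Reactants: 32 bridged N–H imide
Product: 33 primary alcohol (C21–OH)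
Conditions: HF·pyridine, pyridine, THF, 0 °C to rt
Reagents that add atoms: none
Why: Buffered fluoride removes the neopentyl silyl ether without generating an alkoxide that could attack the neighbouring imide carbonyl.

Step 23
Reactants: 33 primary alcohol
Product: 34 acetate
Conditions: Ac2O, pyridine, 0 °C to rt
Reagents that add atoms: acetic anhydride CC(=O)OC(C)=O
Why: The primary alcohol is acetylated under conditions that do not acylate the imide nitrogen.

Step 24
Reactants: 34 acetate
Product: 35 aldehyde (C17)
Conditions: Rh(acac)(CO)2 (2 mol%), tris(2,4-di-tert-butylphenyl) phosphite (8 mol%), CO/H2 (1:1, 20 bar), toluene, 70 °C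
Reagents that add atoms: carbon monoxide [C-]#[O+]
Why: In rhodium-catalysed hydroformylation a vinyl group on a quaternary carbon gives only the linear aldehyde (Keulemans rule), and the tetrasubstituted C6=C7 alkene should not react.

Step 25
Reactants: 35 aldehyde; 36 (S)-4-benzyl-3-propanoyl-1,3-oxazolidin-2-one
Product: 38 syn aldol adduct, via Z-boron enolate 37 (not isolated)
Conditions: 36, Bu2BOTf (1.2 equiv), i-Pr2NEt (1.4 equiv), CH2Cl2, −78 to 0 °C; then 35, −78 to 0 °C; pH 7 buffer, MeOH, 30% H2O2, 0 °C
Reagents that add atoms: none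
Why: The Evans syn aldol reaction through the Z-boron enolate and a Zimmerman–Traxler chair should set C17 (R) and C18 under control of the auxiliary alone; the boron enolate, which survives the ammonium triflate formed with it, should tolerate the imide N–H.

Step 26
Reactants: 38 syn aldol adduct
Product: 39 diol (C17–OH, C19–OH)
Conditions: NaBH4 (4 equiv), THF/H2O (4:1), 0 °C to rt
Reagents that add atoms: none
Why: Borohydride should reduce the activated N-acyl oxazolidinone carbonyl to the primary alcohol, while the N–H imide is largely present as its unreactive anion at this pH and the methyl ester and acetate react slowly.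

Step 27
Reactants: 39 diol
Product: 40 N-alkyl imide (ring E closed)
Conditions: PPh3 (2 equiv), DIAD (2 equiv), toluene/THF, 3 mM, 0 °C to rt
Reagents that add atoms: none
Why: In a Mitsunobu reaction the acidic imide N–H should be alkylated by the primary C19 alcohol in preference to the secondary C17 alcohol, as known for medium-ring closure on acidic N–H groups, and the cis arm on C2 holds the alcohol over the imide.

Step 28
Reactants: 40 N-alkyl imide
Product: 41 hydroxy lactam (C14–OH, epimers)
Conditions: NaBH4, MeOH/CH2Cl2 (1:1), −20 to 0 °C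
Reagents that add atoms: none
Why: Mono-reduction of the imide should occur at the less hindered carbonyl C14, since C13 is shielded by the quaternary carbons C1 and C2.

Step 29
Reactants: 41 hydroxy lactam
Product: 42 target
Conditions: Et3SiH (10 equiv), BF3·OEt2 (3 equiv), CH2Cl2, −78 to −30 °C
Reagents that add atoms: none
Why: The Lewis acid ionises the N-acyl hemiaminal to an N-acyliminium ion that the silane reduces to C14H2; low temperature and excess silane are chosen so that hydride capture outruns protonation or π-participation of the C6=C7 alkene.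

**Compound list**

1 | cyclopenta-1,3-diene | C1=CCC=C1 | starting material
2 | cyclopent-2-en-1-one | O=C1C=CCC1 | starting material
3 | endo-tricyclo[5.2.1.0^2,6]dec-8-en-3-one (cyclopentanone ring under the C8=C9 bridge) | O=C1CC[C@H]2[C@@H]1[C@@H]1C[C@H]2C=C1 | intermediate
4 | endo-tricyclo[5.2.1.0^2,6]dec-8-en-3-ol, OH on the concave face | O[C@@H]1CC[C@H]2[C@@H]1[C@@H]1C[C@H]2C=C1 | intermediate
5 | hydroxy diacid: cis-bicyclo[3.3.0]octane, CO2H on C1 and C9 (both cis to ring B), OH on C6 cis to C13 | OC(=O)[C@@H]1C[C@H](C(=O)O)[C@@H]2[C@H](O)CC[C@H]12 | intermediate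
6 | lactone acid (C13 lactonised onto C6–O, free CO2H on C9) | OC(=O)[C@@H]1C[C@@H]2C(=O)O[C@@H]3CC[C@H]1[C@H]23 | intermediate
7 | lactone methyl ester | COC(=O)[C@@H]1C[C@@H]2C(=O)O[C@@H]3CC[C@H]1[C@H]23 | intermediate
8 | lithium hydroxy carboxylate | [Li+].COC(=O)[C@@H]1C[C@H](C(=O)[O-])[C@@H]2[C@H](O)CC[C@H]12 | intermediate
9 | keto acid: cis-fused bicyclo[3.3.0]octan-2-one (C6 ketone), CO2H on C1 and CO2Me on C9 on the concave face | COC(=O)[C@@H]1C[C@H](C(=O)O)[C@@H]2C(=O)CC[C@H]12 | intermediate
10 | but-2-yne-1,4-diol | OCC#CCO | starting material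
11 | 4-[(tert-butyldimethylsilyl)oxy]but-2-yn-1-ol | OCC#CCO[Si](C)(C)C(C)(C)C | intermediate
12 | sodium alkenylalanate (five-membered oxaaluminacycle) | [Na+].COCCO[Al-]1(OCCOC)OCC=C1CO[Si](C)(C)C(C)(C)C | intermediate
13 | (Z)-4-[(tert-butyldimethylsilyl)oxy]-3-iodobut-2-en-1-ol | OC/C=C(\I)CO[Si](C)(C)C(C)(C)C | intermediate
14 | triethylsilyl ether of 13 | CC[Si](CC)(CC)OC/C=C(\I)CO[Si](C)(C)C(C)(C)C | intermediate
15 | alkenyl pinacol boronate, boron cis to CH2OSiEt3 | CC[Si](CC)(CC)OC/C=C(\B1OC(C)(C)C(C)(C)O1)CO[Si](C)(C)C(C)(C)C | intermediate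
16 | (E)-but-2-ene-1,4-diol | OC/C=C/CO | starting material
17 | (E)-4-[(4-methoxybenzyl)oxy]but-2-en-1-ol | OC/C=C/COCc1ccc(OC)cc1 | intermediate
18 | diethyl (E)-4-[(4-methoxybenzyl)oxy]but-2-enyl phosphate | CCOP(=O)(OCC)OC/C=C/COCc1ccc(OC)cc1 | intermediate
19 | (2E,4S)-skipped diene, triethylsilyl ether of 20 | CC[Si](CC)(CC)OC/C=C(/CO[Si](C)(C)C(C)(C)C)[C@@H](COCc1ccc(OC)cc1)C=C | intermediate
20 | (2E,4S)-3-{[(tert-butyldimethylsilyl)oxy]methyl}-4-{[(4-methoxybenzyl)oxy]methyl}hexa-2,5-dien-1-ol (CH2OH cis to the stereogenic CH) | OC/C=C(/CO[Si](C)(C)C(C)(C)C)[C@@H](COCc1ccc(OC)cc1)C=C | intermediate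
21 | keto ester of 9 with 20 | COC(=O)[C@@H]1C[C@H](C(=O)OC/C=C(/CO[Si](C)(C)C(C)(C)C)[C@@H](COCc3ccc(OC)cc3)C=C)[C@@H]2C(=O)CC[C@H]12 | intermediate
22 | enol triflate, C6=C7 at the ring fusion | COC(=O)[C@@H]1C[C@H](C(=O)OC/C=C(/CO[Si](C)(C)C(C)(C)C)[C@@H](COCc3ccc(OC)cc3)C=C)C2=C(OS(=O)(=O)C(F)(F)F)CC[C@H]12 | intermediate
23 | B-alkyl-9-BBN adduct at C5 | COC(=O)[C@@H]1C[C@H](C(=O)OC/C=C(/CO[Si](C)(C)C(C)(C)C)[C@@H](COCc3ccc(OC)cc3)CCB3C4CCCC3CCC4)C2=C(OS(=O)(=O)C(F)(F)F)CC[C@H]12 | intermediate
24 | eleven-membered allylic lactone fused to the diquinane; E alkene by CIP (ring-cis); C1–H configuration (C13 cis to the C9 ester) is immaterial | COC(=O)[C@@H]1C[C@@H]2C(=O)OC/C=C(/CO[Si](C)(C)C(C)(C)C)[C@@H](COCc4ccc(OC)cc4)CCC3=C2[C@@H]1CC3 | intermediate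
25 | cyclic trimethylsilyl ketene acetal (ring O cis to C7) | COC(=O)[C@@H]1C/C2=C(\O[Si](C)(C)C)OC/C=C(/CO[Si](C)(C)C(C)(C)C)[C@@H](COCc4ccc(OC)cc4)CCC3=C2[C@@H]1CC3 | intermediate
26 | trimethylsilyl ester of 27 | COC(=O)[C@@H]1C[C@@]2(C(=O)O[Si](C)(C)C)C3=C(CC[C@H](COCc4ccc(OC)cc4)[C@@]2(C=C)CO[Si](C)(C)C(C)(C)C)CC[C@H]13 | intermediate
27 | tricyclic cycloheptene acid: CO2H on C1; vinyl and CH2OSi(t-Bu)Me2 on C2; CH2O(4-methoxybenzyl) on C3; C13, vinyl and C14 all cis | COC(=O)[C@@H]1C[C@@]2(C(=O)O)C3=C(CC[C@H](COCc4ccc(OC)cc4)[C@@]2(C=C)CO[Si](C)(C)C(C)(C)C)CC[C@H]13 | intermediate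
28 | hydroxy acid (C14–OH) | COC(=O)[C@@H]1C[C@@]2(C(=O)O)C3=C(CC[C@H](CO)[C@@]2(C=C)CO[Si](C)(C)C(C)(C)C)CC[C@H]13 | intermediate
29 | C13,C14-diacid | COC(=O)[C@@H]1C[C@@]2(C(=O)O)C3=C(CC[C@H](C(=O)O)[C@@]2(C=C)CO[Si](C)(C)C(C)(C)C)CC[C@H]13 | intermediate
30 | bridged cyclic anhydride (C13–O–C14) | COC(=O)[C@@H]1C[C@@]2(C(=O)OC5=O)C3=C(CC[C@H]5[C@@]2(C=C)CO[Si](C)(C)C(C)(C)C)CC[C@H]13 | intermediate
31 | amic acid (C14 primary amide, C13 acid) | COC(=O)[C@@H]1C[C@@]2(C(=O)O)C3=C(CC[C@H](C(N)=O)[C@@]2(C=C)CO[Si](C)(C)C(C)(C)C)CC[C@H]13 | intermediate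
32 | bridged N–H imide (ring D) | COC(=O)[C@@H]1C[C@@]2(C(=O)NC5=O)C3=C(CC[C@H]5[C@@]2(C=C)CO[Si](C)(C)C(C)(C)C)CC[C@H]13 | intermediate
33 | imide alcohol (C21–OH) | COC(=O)[C@@H]1C[C@@]2(C(=O)NC5=O)C3=C(CC[C@H]5[C@@]2(C=C)CO)CC[C@H]13 | intermediate
34 | imide acetate | COC(=O)[C@@H]1C[C@@]2(C(=O)NC5=O)C3=C(CC[C@H]5[C@@]2(C=C)COC(C)=O)CC[C@H]13 | intermediate
35 | imide aldehyde (C2–CH2CH2CHO) | COC(=O)[C@@H]1C[C@@]2(C(=O)NC5=O)C3=C(CC[C@H]5[C@@]2(CCC=O)COC(C)=O)CC[C@H]13 | intermediate
36 | (S)-4-benzyl-3-propanoyl-1,3-oxazolidin-2-one | CCC(=O)N1[C@@H](Cc2ccccc2)COC1=O | starting material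
37 | Z-dibutylboron enolate of 36 | C/C=C(\OB(CCCC)CCCC)N1[C@@H](Cc2ccccc2)COC1=O | intermediate
38 | syn aldol adduct (17R, 18 as in target) | COC(=O)[C@@H]1C[C@@]2(C(=O)NC5=O)C3=C(CC[C@H]5[C@@]2(CC[C@@H](O)[C@H](C)C(=O)N6[C@@H](Cc7ccccc7)COC6=O)COC(C)=O)CC[C@H]13 | intermediate
39 | imide diol (C17–OH, C19–OH) | COC(=O)[C@@H]1C[C@@]2(C(=O)NC5=O)C3=C(CC[C@H]5[C@@]2(CC[C@@H](O)[C@H](C)CO)COC(C)=O)CC[C@H]13 | intermediate
40 | N-alkyl imide with rings D and E closed | COC(=O)[C@@H]1C[C@@]2(C(=O)N6C5=O)C3=C(CC[C@H]5[C@@]2(CC[C@@H](O)[C@H](C)C6)COC(C)=O)CC[C@H]13 | intermediate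
41 | hydroxy lactam (C14–OH, both epimers; this centre is removed in step 29) | COC(=O)[C@@H]1C[C@@]2(C(=O)N6C5O)C3=C(CC[C@H]5[C@@]2(CC[C@@H](O)[C@H](C)C6)COC(C)=O)CC[C@H]13 | intermediate
42 | CNP0296366.1 | COC(=O)[C@@H]1C[C@@]23C(=O)N4C[C@@H](CCC5=C2[C@@H]1CC5)[C@]3(COC(C)=O)CC[C@@H](O)[C@H](C)C4 | target

**Count and risks**

Total step count: 29. Longest linear sequence: 22 steps (10 to 42 through steps 6–9, 12–29).

Steps most likely to fail:

1. Step 17. The [3,3] shift between two fully substituted termini may be slower than C-silylation, ketene loss or decomposition of the ketene acetal, or the allyl terminus may add to the wrong face of the dienolate.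

2. Step 16. Oligomerisation, protodeboronation or β-hydride elimination may outpace closure of the eleven-membered ring. Fallback: the two unions are reversed and the ring is closed at the ester. Keto acid 9 is converted into the tert-butyl keto ester F1 (tert-butyl 2,2,2-trichloroacetimidate, cat. BF3·OEt2) and then into the tert-butyl ester enol triflate F2 (Tf2O, 2,6-di-tert-butyl-4-methylpyridine). Intermolecular B-alkyl Suzuki coupling with the 9-BBN adduct of diene 19 gives the coupled seco ester F3. Me3SiOTf/2,6-lutidine followed by PPTS/MeOH removes the tert-butyl and triethylsilyl groups to give the seco hydroxy acid F4, and Yamaguchi macrolactonisation (2,4,6-trichlorobenzoyl chloride, Et3N, then DMAP, toluene, high dilution) returns to lactone 24.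

3. Step 15. Proton loss on the methylene side (C12) would give the regioisomeric enol triflate. Fallback: the enolate position is fixed by a halogen atom. Keto acid 9 is brominated under acid catalysis (Br2, AcOH) at the ring-fusion carbon to give the C7-bromo keto acid F5, which is esterified with alcohol 20 (EDC, DMAP) to the C7-bromo keto ester F6. Zn/Me3SiCl then gives the regiodefined trimethylsilyl enol ether F7, and CsF/PhNTf2 converts it into enol triflate 22.

Further compounds
F1 | step 16 | tert-butyl keto ester | COC(=O)[C@@H]1C[C@H](C(=O)OC(C)(C)C)[C@@H]2C(=O)CC[C@H]12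
F2 | step 16 | tert-butyl ester enol triflate | COC(=O)[C@@H]1C[C@H](C(=O)OC(C)(C)C)C2=C(OS(=O)(=O)C(F)(F)F)CC[C@H]12
F3 | step 16 | coupled seco ester | COC(=O)[C@@H]1C[C@H](C(=O)OC(C)(C)C)C2=C(CC[C@H](COCc3ccc(OC)cc3)/C(CO[Si](C)(C)C(C)(C)C)=C\CO[Si](CC)(CC)CC)CC[C@H]12
F4 | step 16 | seco hydroxy acid | COC(=O)[C@@H]1C[C@H](C(=O)O)C2=C(CC[C@H](COCc3ccc(OC)cc3)/C(CO[Si](C)(C)C(C)(C)C)=C\CO)CC[C@H]12
F5 | step 15 | C7-bromo keto acid | COC(=O)[C@@H]1C[C@H](C(=O)O)[C@]2(Br)C(=O)CC[C@H]12
F6 | step 15 | C7-bromo keto ester | COC(=O)[C@@H]1C[C@H](C(=O)OC/C=C(/CO[Si](C)(C)C(C)(C)C)[C@@H](COCc3ccc(OC)cc3)C=C)[C@]2(Br)C(=O)CC[C@H]12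
F7 | step 15 | trimethylsilyl enol ether | COC(=O)[C@@H]1C[C@H](C(=O)OC/C=C(/CO[Si](C)(C)C(C)(C)C)[C@@H](COCc3ccc(OC)cc3)C=C)C2=C(O[Si](C)(C)C)CC[C@H]12
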